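Ring B is disconnected last. Its phenol carbon C1, the chain-bearing C5 and the unsubstituted C4 and C6 come from a 3-alkylcyclobutenone; C2 and the oxygenated C3 come from a silyl ynol ether, so the meta-dioxygen, 5-alkyl pattern of this resorcinol is what the key step exploits. Heating the cyclobutenone, which already holds the complete (R)-ester with ring A as its bis(benzyl) ether, with (triisopropylsilyloxy)acetylene forms the C1–C2 and C3–C4 bonds and recloses the six-membered ring in one neutral operation. The hindered ester is made by Mitsunobu inversion, so the stereocentre is bought as (S)-2-propyloxirane; desilylation and hydrogenolysis finish the synthesis.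

Key step: step 10

Remark on the chemistry: ring B is numbered C1 (the carbon that receives the free hydroxyl in the key step), C2, C3 (silyloxy carbon), C4, C5 (chain carbon), C6. The 2,6-disubstituted acid is assumed too hindered for reliable acyl-transfer esterification, so the ester is made by O-alkylation with inversion; the (R)-carbinol of the target therefore comes from the (S)-epoxide.

Step 1
Reactants: 1 3,5-bis(benzyloxy)benzyl bromide; 2 decylmagnesium bromide
Product: 3 1,3-bis(benzyloxy)-5-undecylbenzene
Conditions: Li2CuCl4 (3 mol%), THF, −20 °C to rt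
Reagents that add atoms: none
Why: Copper-catalysed Grignard cross-coupling (Kochi type) of a primary alkylmagnesium bromide with a benzylic bromide should form the sp3–sp3 bond cleanly at low temperature, and aryl benzyl ethers are inert to the Grignard reagent.

Step 2
Reactants: 3 1,3-bis(benzyloxy)-5-undecylbenzene
Product: 5 2,4-bis(benzyloxy)-6-undecylbenzaldehyde, via aryliminium chloride 4 (not isolated)
Conditions: POCl3, DMF, 0 to 70 °C; then ice-water
Reagents that add atoms: N,N-dimethylformamide, CN(C)C=O; water, O; phosphoryl chloride, O=P(Cl)(Cl)Cl (chloride of 4 only)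
Why: Vilsmeier–Haack formylation should attack the ring position para to one benzyloxy group and ortho to the other, next to the alkyl chain, in preference to the doubly flanked position between the two ethers, as it does with orcinol diethers, and water hydrolyses the iminium salt to the aldehyde.

Step 3
Reactants: 5 2,4-bis(benzyloxy)-6-undecylbenzaldehyde
Product: 6 2,4-bis(benzyloxy)-6-undecylbenzoic acid
Conditions: NaClO2, NaH2PO4, 2-methylbut-2-ene, t-BuOH/THF/H2O, rt
Reagents that add atoms: sodium chlorite, [Na+].[O-]Cl=O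
Why: Pinnick oxidation converts the hindered, electron-rich aldehyde into the acid under buffered conditions, while 2-methylbut-2-ene traps hypochlorous acid before it can chlorinate ring A.

Step 4
Reactants: 7 1-bromo-6-chlorohexane; 8 (S)-2-propyloxirane
Product: 10 (S)-11-chloroundecan-4-ol, via 6-chlorohexylmagnesium bromide 9 (not isolated)
Conditions: Mg, THF, 40 °C; then CuI (10 mol%), 8, THF, −30 to 0 °C; H2O quench
Reagents that add atoms: magnesium, [Mg] (in 9 only)
Why: Magnesium inserts selectively into the C–Br bond, and copper-catalysed SN2 opening of the monosubstituted epoxide at its unsubstituted carbon (Grignard epoxide opening) leaves the purchased stereocentre untouched, so the (S)-alcohol should result.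

Step 5
Reactants: 10 (S)-11-chloroundecan-4-ol; 11 lithium acetylide–ethylenediamine complex
Product: 12 (S)-tridec-12-yn-4-ol
Conditions: 11 (3 equiv), NaI (cat.), DMSO, rt to 40 °C
Reagents that add atoms: none
Why: SN2 alkynylation of a primary alkyl chloride by lithium acetylide in DMSO, assisted by in situ Finkelstein exchange, tolerates the remote secondary alkoxide and does not involve the stereocentre.

Step 6
Reactants: 6 2,4-bis(benzyloxy)-6-undecylbenzoic acid; 12 (S)-tridec-12-yn-4-ol
Product: 13 (R)-tridec-12-yn-4-yl 2,4-bis(benzyloxy)-6-undecylbenzoate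
Conditions: PPh3, DIAD, THF, 0 °C to rt
Reagents that add atoms: none
Why: Mitsunobu esterification forms the C–O bond by carboxylate attack on the oxyphosphonium-activated alcohol, so the shielding of the 2,6-disubstituted acyl carbon does not matter, and the SN2 inversion turns the (S)-carbinol into the (R)-ester.

Step 7
Reactants: 13 (R)-tridec-12-yn-4-yl 2,4-bis(benzyloxy)-6-undecylbenzoate; 14 trichloroacetyl chloride
Product: 16 (R)-11-(4,4-dichloro-3-oxocyclobut-1-en-1-yl)undecan-4-yl 2,4-bis(benzyloxy)-6-undecylbenzoate, via dichloroketene 15 (not isolated)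
Conditions: Zn(Cu), Et2O/DME, rt, slow addition of 14
Reagents that add atoms: none
Why: Ketene–alkyne [2+2] cycloaddition of dichloroketene, generated by zinc dechlorination of the acid chloride, joins the ketene carbonyl carbon to the unsubstituted alkyne carbon and should give the 3-alkyl-4,4-dichlorocyclobutenone, with DME tying up ZnCl2 so that the ester and benzyl ethers are spared.

Step 8
Reactants: 16 (R)-11-(4,4-dichloro-3-oxocyclobut-1-en-1-yl)undecan-4-yl 2,4-bis(benzyloxy)-6-undecylbenzoate
Product: 17 (R)-11-(3-oxocyclobut-1-en-1-yl)undecan-4-yl 2,4-bis(benzyloxy)-6-undecylbenzoate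
Conditions: Zn, AcOH, TMEDA, EtOH/THF, 0 °C
Reagents that add atoms: none
Why: Zinc-mediated reductive dechlorination of the α,α-dichloro ketone under amine-buffered conditions at 0 °C should remove both chlorines without reducing or isomerising the strained enone, and the ester and benzyl ethers are inert.

Step 9
Reactants: 18 3-phenylisoxazole
Product: 20 (triisopropylsilyloxy)acetylene, via lithium ethynolate 19 (not isolated)
Conditions: n-BuLi, THF, −78 °C; then i-Pr3SiOTf, −78 to 0 °C
Reagents that add atoms: triisopropylsilyl trifluoromethanesulfonate, CC(C)[Si](OS(=O)(=O)C(F)(F)F)(C(C)C)C(C)C; n-butyllithium, [Li]CCCC (lithium of 19 only)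
Why: Deprotonation at C5 of the isoxazole is followed by cycloreversion to benzonitrile and the lithium ynolate (base-induced fragmentation of 3-aryl-isoxazoles unsubstituted at C5), and the bulky, hard silyl triflate should silylate the ynolate on oxygen (O-silylation of a lithium ynolate) to give the ynol ether and not the silylketene.

Step 10
Reactants: 17 (R)-11-(3-oxocyclobut-1-en-1-yl)undecan-4-yl 2,4-bis(benzyloxy)-6-undecylbenzoate; 20 (triisopropylsilyloxy)acetylene
Product: 25 (R)-11-[3-hydroxy-5-(triisopropylsilyloxy)phenyl]undecan-4-yl 2,4-bis(benzyloxy)-6-undecylbenzoate, via vinylketene 21 (not isolated), via 4-vinylcyclobutenone 22 (not isolated), via dienylketene 23 (not isolated), via cyclohexadienone 24 (not isolated)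
Conditions: 20 (2 equiv), toluene, 80 °C, then 110 °C, argon
Reagents that add atoms: none
Why: Heat opens cyclobutenone 17 by 4π electrocyclic ring opening to vinylketene 21, whose ketene C=C adds [2+2] to the electron-rich triple bond of 20 to give 4-vinylcyclobutenone 22; a second 4π opening gives dienylketene 23, which closes to cyclohexadienone 24 and tautomerises to the phenol. The closest known reaction type is the Danheiser benzannulation of 3-substituted cyclobutenones with alkoxy- and trialkylsilyloxyalkynes, which delivers resorcinol monoethers. Ring B is closed by a thermal disrotatory 6π electrocyclisation that joins the ketene carbon C1 to the terminal methylene C6, after the cycloaddition has made the C1–C2 and C3–C4 bonds. No stereocentre is formed in the product, since the sp3 ring carbon of 22 is lost on ring opening, and the existing carbinol centre lies far from the reacting π system. The step needs regiocontrol in the ketene–alkyne cycloaddition, and the polarisation of the ynol ether secures it: its unsubstituted nucleophilic carbon bonds to the electrophilic ketene carbon, so the silyloxy group ends up meta to the new hydroxyl and the chain sits on C5. The cascade is neutral and needs no reagent, so the ester and the benzyl ethers of ring A should pass through unchanged.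

Step 11
Reactants: 25 (R)-11-[3-hydroxy-5-(triisopropylsilyloxy)phenyl]undecan-4-yl 2,4-bis(benzyloxy)-6-undecylbenzoate
Product: 26 (R)-11-(3,5-dihydroxyphenyl)undecan-4-yl 2,4-bis(benzyloxy)-6-undecylbenzoate
Conditions: TBAF, AcOH, THF, 0 °C
Reagents that add atoms: none
Why: Fluoride-mediated cleavage of the aryl silyl ether, buffered with acetic acid so that the phenoxide is protonated at once, should leave the hindered ester and the benzyl ethers intact.

Step 12
Reactants: 26 (R)-11-(3,5-dihydroxyphenyl)undecan-4-yl 2,4-bis(benzyloxy)-6-undecylbenzoate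
Product: 27 (R)-11-(3,5-dihydroxyphenyl)undecan-4-yl 2,4-dihydroxy-6-undecylbenzoate (CNP0146287.1)
Conditions: H2 (1 atm), Pd/C, EtOAc/EtOH, rt
Reagents that add atoms: none
Why: Catalytic hydrogenolysis cleaves only the two benzylic C–O bonds of the aryl benzyl ethers, because the ester is a non-benzylic secondary alkyl benzoate and the stereocentre is not involved.

Compound list

1 | 3,5-bis(benzyloxy)benzyl bromide | BrCc1cc(OCc2ccccc2)cc(OCc2ccccc2)c1 | starting material
2 | decylmagnesium bromide | CCCCCCCCCC[Mg]Br | starting material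
3 | 1,3-bis(benzyloxy)-5-undecylbenzene | CCCCCCCCCCCc1cc(OCc2ccccc2)cc(OCc2ccccc2)c1 | intermediate
4 | N-[2,4-bis(benzyloxy)-6-undecylbenzylidene]-N-methylmethanaminium chloride (not isolated) | CCCCCCCCCCCc1cc(OCc2ccccc2)cc(OCc2ccccc2)c1C=[N+](C)C.[Cl-] | intermediate
5 | 2,4-bis(benzyloxy)-6-undecylbenzaldehyde | CCCCCCCCCCCc1cc(OCc2ccccc2)cc(OCc2ccccc2)c1C=O | intermediate
6 | 2,4-bis(benzyloxy)-6-undecylbenzoic acid | CCCCCCCCCCCc1cc(OCc2ccccc2)cc(OCc2ccccc2)c1C(=O)O | intermediate
7 | 1-bromo-6-chlorohexane | ClCCCCCCBr | starting material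
8 | (S)-2-propyloxirane | CCC[C@H]1CO1 | starting material
9 | 6-chlorohexylmagnesium bromide (not isolated) | ClCCCCCC[Mg]Br | intermediate
10 | (S)-11-chloroundecan-4-ol | CCC[C@H](O)CCCCCCCCl | intermediate
11 | lithium acetylide–ethylenediamine complex | [Li]C#C.NCCN | starting material
12 | (S)-tridec-12-yn-4-ol | CCC[C@H](O)CCCCCCCC#C | intermediate
13 | (R)-tridec-12-yn-4-yl 2,4-bis(benzyloxy)-6-undecylbenzoate | CCCCCCCCCCCc1cc(OCc2ccccc2)cc(OCc2ccccc2)c1C(=O)O[C@H](CCC)CCCCCCCC#C | intermediate
14 | trichloroacetyl chloride | ClC(Cl)(Cl)C(Cl)=O | starting material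
15 | dichloroketene (not isolated) | ClC(Cl)=C=O | intermediate
16 | (R)-11-(4,4-dichloro-3-oxocyclobut-1-en-1-yl)undecan-4-yl 2,4-bis(benzyloxy)-6-undecylbenzoate | CCCCCCCCCCCc1cc(OCc2ccccc2)cc(OCc2ccccc2)c1C(=O)O[C@H](CCC)CCCCCCCC1=CC(=O)C1(Cl)Cl | intermediate
17 | (R)-11-(3-oxocyclobut-1-en-1-yl)undecan-4-yl 2,4-bis(benzyloxy)-6-undecylbenzoate | CCCCCCCCCCCc1cc(OCc2ccccc2)cc(OCc2ccccc2)c1C(=O)O[C@H](CCC)CCCCCCCC1=CC(=O)C1 | intermediate
18 | 3-phenylisoxazole | c1ccc(cc1)-c1ccon1 | starting material
19 | lithium ethynolate (not isolated) | [Li]OC#C | intermediate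
20 | (triisopropylsilyloxy)acetylene | C#CO[Si](C(C)C)(C(C)C)C(C)C | intermediate
21 | (R)-12-methylidene-14-oxotetradec-13-en-4-yl 2,4-bis(benzyloxy)-6-undecylbenzoate (vinylketene, not isolated) | CCCCCCCCCCCc1cc(OCc2ccccc2)cc(OCc2ccccc2)c1C(=O)O[C@H](CCC)CCCCCCCC(=C)C=C=O | intermediate
22 | (R)-12-[2-oxo-4-(triisopropylsilyloxy)cyclobut-3-en-1-yl]tridec-12-en-4-yl 2,4-bis(benzyloxy)-6-undecylbenzoate (both configurations at the ring carbon, not isolated) | CCCCCCCCCCCc1cc(OCc2ccccc2)cc(OCc2ccccc2)c1C(=O)O[C@H](CCC)CCCCCCCC(=C)C1C(=O)C=C1O[Si](C(C)C)(C(C)C)C(C)C | intermediate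
23 | (4R,13E)-12-methylidene-16-oxo-14-(triisopropylsilyloxy)hexadeca-13,15-dien-4-yl 2,4-bis(benzyloxy)-6-undecylbenzoate (dienylketene, not isolated) | CCCCCCCCCCCc1cc(OCc2ccccc2)cc(OCc2ccccc2)c1C(=O)O[C@H](CCC)CCCCCCCC(=C)/C=C(O[Si](C(C)C)(C(C)C)C(C)C)\C=C=O | intermediate
24 | (R)-11-[5-oxo-3-(triisopropylsilyloxy)cyclohexa-1,3-dien-1-yl]undecan-4-yl 2,4-bis(benzyloxy)-6-undecylbenzoate (not isolated) | CCCCCCCCCCCc1cc(OCc2ccccc2)cc(OCc2ccccc2)c1C(=O)O[C@H](CCC)CCCCCCCC1=CC(O[Si](C(C)C)(C(C)C)C(C)C)=CC(=O)C1 | intermediate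
25 | (R)-11-[3-hydroxy-5-(triisopropylsilyloxy)phenyl]undecan-4-yl 2,4-bis(benzyloxy)-6-undecylbenzoate | CCCCCCCCCCCc1cc(OCc2ccccc2)cc(OCc2ccccc2)c1C(=O)O[C@H](CCC)CCCCCCCc1cc(O)cc(O[Si](C(C)C)(C(C)C)C(C)C)c1 | intermediate
26 | (R)-11-(3,5-dihydroxyphenyl)undecan-4-yl 2,4-bis(benzyloxy)-6-undecylbenzoate | CCCCCCCCCCCc1cc(OCc2ccccc2)cc(OCc2ccccc2)c1C(=O)O[C@H](CCC)CCCCCCCc1cc(O)cc(O)c1 | intermediate
27 | (R)-11-(3,5-dihydroxyphenyl)undecan-4-yl 2,4-dihydroxy-6-undecylbenzoate | CCCCCCCCCCCc1cc(O)cc(O)c1C(=O)O[C@H](CCC)CCCCCCCc1cc(O)cc(O)c1 | target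

Total step count: 12.
Longest linear sequence: 9 steps (steps 1, 2, 3, 6, 7, 8, 10, 11, 12).

Steps most likely to fail

1. Step 10. The vinylketene may be captured by the phenol already formed, or may dimerise, and the silyl ynol ether may undergo thermal 1,3-silyl migration to an unreactive silylketene before it is consumed, so the cascade could stall short of ring B. The fallback buys ring B preformed and joins it by an sp3–sp2 coupling; it sets out from chloro alcohol 10 and acid 6 and comes back at target 27. Mitsunobu esterification of 10 with 6 (PPh3, DIAD, THF) should give (R)-11-chloroundecan-4-yl 2,4-bis(benzyloxy)-6-undecylbenzoate F1. Finkelstein exchange (NaI, butanone, reflux) gives (R)-11-iodoundecan-4-yl 2,4-bis(benzyloxy)-6-undecylbenzoate F2. Zinc insertion (Zn, LiCl, THF, 40 °C) gives the alkylzinc iodide F3, which is used without isolation in a Negishi coupling with commercial 1,3-bis(benzyloxy)-5-bromobenzene (Pd(OAc)2, SPhos, THF) to give (R)-11-[3,5-bis(benzyloxy)phenyl]undecan-4-yl 2,4-bis(benzyloxy)-6-undecylbenzoate F4. Hydrogenolysis of all four benzyl ethers (H2, Pd/C) then gives 27.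

2. Step 9. Silylation of the parent ynolate may occur on carbon instead of oxygen, and the volatile, hydrolytically sensitive ynol ether may be lost during separation from benzonitrile. The fallback replaces the silyl ynol ether by a commercial alkyl ynol ether; it sets out from cyclobutenone 17 and comes back at target 27. Heating 17 with ethoxyethyne (toluene, 80 °C), a standard alkoxyalkyne partner for this benzannulation, should give (R)-11-(3-ethoxy-5-hydroxyphenyl)undecan-4-yl 2,4-bis(benzyloxy)-6-undecylbenzoate F5. Hydrogenolysis (H2, Pd/C) gives (R)-11-(3-ethoxy-5-hydroxyphenyl)undecan-4-yl 2,4-dihydroxy-6-undecylbenzoate F6. BBr3 (CH2Cl2, −78 to 0 °C) then cleaves the aryl ethyl ether to give 27; dihydroxybenzoate esters of secondary alcohols of this kind are known to survive boron tribromide dealkylation.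

3. Step 7. ZnCl2-promoted oligomerisation of dichloroketene may outrun cycloaddition to the unactivated alkyne of a large lipophilic substrate, and chlorine removal in step 8 may then be incomplete. The fallback uses a keteniminium in place of the ketene and needs no dechlorination; it sets out from alkyne 13 and comes back at cyclobutenone 17. N,N-Dimethylacetamide, Tf2O and 2,4,6-collidine in 1,2-dichloroethane at reflux generate N,N-dimethylketeniminium triflate F7, which adds [2+2] to the terminal alkyne with the same regiochemistry to give the cyclobuteniminium salt N-[3-{(8R)-8-[2,4-bis(benzyloxy)-6-undecylbenzoyloxy]undecyl}cyclobut-2-en-1-ylidene]-N-methylmethanaminium triflate F8. Hydrolysis with aqueous NaHCO3 gives 17.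

Further compounds

F1 | step 10 | (R)-11-chloroundecan-4-yl 2,4-bis(benzyloxy)-6-undecylbenzoate | CCCCCCCCCCCc1cc(OCc2ccccc2)cc(OCc2ccccc2)c1C(=O)O[C@H](CCC)CCCCCCCCl
F2 | step 10 | (R)-11-iodoundecan-4-yl 2,4-bis(benzyloxy)-6-undecylbenzoate | CCCCCCCCCCCc1cc(OCc2ccccc2)cc(OCc2ccccc2)c1C(=O)O[C@H](CCC)CCCCCCCI
F3 | step 10 | {(8R)-8-[2,4-bis(benzyloxy)-6-undecylbenzoyloxy]undecyl}zinc iodide | CCCCCCCCCCCc1cc(OCc2ccccc2)cc(OCc2ccccc2)c1C(=O)O[C@H](CCC)CCCCCCC[Zn]I
F4 | step 10 | (R)-11-[3,5-bis(benzyloxy)phenyl]undecan-4-yl 2,4-bis(benzyloxy)-6-undecylbenzoate | CCCCCCCCCCCc1cc(OCc2ccccc2)cc(OCc2ccccc2)c1C(=O)O[C@H](CCC)CCCCCCCc1cc(OCc2ccccc2)cc(OCc2ccccc2)c1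
F5 | step 9 | (R)-11-(3-ethoxy-5-hydroxyphenyl)undecan-4-yl 2,4-bis(benzyloxy)-6-undecylbenzoate | CCCCCCCCCCCc1cc(OCc2ccccc2)cc(OCc2ccccc2)c1C(=O)O[C@H](CCC)CCCCCCCc1cc(O)cc(OCC)c1
F6 | step 9 | (R)-11-(3-ethoxy-5-hydroxyphenyl)undecan-4-yl 2,4-dihydroxy-6-undecylbenzoate | CCCCCCCCCCCc1cc(O)cc(O)c1C(=O)O[C@H](CCC)CCCCCCCc1cc(O)cc(OCC)c1
F7 | step 7 | N,N-dimethylketeniminium trifluoromethanesulfonate | C=C=[N+](C)C.[O-]S(=O)(=O)C(F)(F)F
F8 | step 7 | N-[3-{(8R)-8-[2,4-bis(benzyloxy)-6-undecylbenzoyloxy]undecyl}cyclobut-2-en-1-ylidene]-N-methylmethanaminium trifluoromethanesulfonate | CCCCCCCCCCCc1cc(OCc2ccccc2)cc(OCc2ccccc2)c1C(=O)O[C@H](CCC)CCCCCCCC1=CC(=[N+](C)C)C1.[O-]S(=O)(=O)C(F)(F)F
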